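Starting material and product add up to about the charge in both runs, with a scatter of 1 percentage point on each reading, so we take two flasks at equal conversion to hold the same mixture, and what may still differ between them is the enzyme.

common to all: starting material 49 mM

| flask | enzyme | remark |
|---|---|---|
| theta | 4.9 µM | the very flask that is asked about, followed so far |
| eta | 3.3 µM | run made earlier |
| flask | 4.9 µM |  |

| run | time / min | product / % | starting material / % |
|---|---|---|---|
| theta | 0.333 | 3.7 | 95.6 |
| theta | 0.500 | 5.4 | 92.9 |
| theta | 0.833 | 10.5 | 89.9 |
| theta | 1.33 | 13.6 | 84.3 |
| theta | 2.00 | 19.5 | 77.5 |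
| theta | 3.00 | 25.4 | 74.2 |
| theta | 5.00 | 34.6 | 63.7 |
| eta | 4.00 | 24.3 | 77.5 |
| eta | 8.00 | 35.0 | 66.0 |
| eta | 10.0 | 38.6 | 61.9 |
| eta | 15.0 | 52.2 | 50.2 |
| eta | 20.0 | 60.3 | 37.3 |
| eta | 25.0 | 70.9 | 28.6 |

(readings scatter by 1 percentage point)

* factor on the rate of making product when 10% of the starting material are converted if enzyme is charged twice over
* factor on the rate when 10% of the starting material are converted if enzyme is charged at 0.50 µM instead

Take the main step first: starting material goes to product on enzyme, at a rate proportional to working enzyme. The factors are then ratios of charges, 2 on doubling and 0.102 at 0.50 µM. Add saturation or product holding the enzyme: these act through the mixture, which is equal at 10%, so they cancel in both factors.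

One more process needs asking about: does an enzyme molecule stay at work? We compare its chances early and late through the slope s, the logarithm of the ratio of two starting-material readings over the time between them. In the theta run s is 0.128 min⁻¹ up to 0.833 min, about 10% conversion. In the eta run s is 0.0515 min⁻¹ from 10.0 min to 25.0 min, no lower than the 0.0375 min⁻¹ from 4.00 min to 10.0 min, so these readings show no further loss of activity after 4.00 min. Per unit of enzyme charged, the late slope over the early one is the fade factor g, the chance of working late in the eta run over the chance of working up to about 10% in the theta run: 0.598. This is a reading, with its scatter and the change of mixture between the stretches in it.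

At 0.50 µM, even plain enzyme × time puts 10% at 8.16 min, later than 4.00 min, so we count that enzyme as faded. Our estimate of the ratio is therefore 0.0610, and doubling, which reaches 10% sooner, gives somewhat above 2.

The forecast gives 2 and 0.102: “Rate at fixed conversion should therefore scale with enzyme”. At 0.50 µM we differ from it, 0.0610 against 0.102.

The simulation gives 2.28 and 0.0472.

    enzyme ⇌ dormant form (K = 1.80, k = 0.00570 s⁻¹)
    starting material + enzyme → product + enzyme, rate k2*[starting material]*[enzyme]/(1 + ([starting material]/Km2) + ([product]/Kp2)) (26.0 mM, 0.0840 M, k = 1400 M⁻¹ s⁻¹)

Taking away the path from enzyme to dormant form brings the apparent order in enzyme from 1.3 to 1.0. It also raises this flask's rate at 10% to 1.29 times the actual one, so at 0.822 min the working enzyme is 77.2% of the charge. By 12.5 min this flask holds 35.8% as enzyme, so its g is 0.463, below our reading of 0.598. Carried to the 0.50 µM flask, that g times 0.102 gives 0.0472.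

The readings were computed from invented constants; the scatter is artificial.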